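**Retrosynthetic overview**
1. Target 8 ⇐ its O-benzyl ether 7 (hydrogenolysis as the last step).
2. 7 ⇐ C(sp3)–C(sp3) disconnection between the chromone 2-CH2 and the benzylic CH2: 6,7-dimethoxy-2-methylchromone 3 + benzylic alcohol 4 (proposed new hydrogen-borrowing vinylogous alkylation).
3. 3 ⇐ β-diketone 2 (cyclodehydration closes the γ-pyrone) ⇐ acetophenone 1 + ethyl acetate (Claisen condensation).
4. Ring order: both benzene rings are bought; the pyrone ring is closed in step 2; the arylethyl chain is attached in step 3.

Assumption: the target has no stereocentre or other stereogenic element (it is achiral), so "single enantiomer" needs no stereocontrol; 1 and 4 are taken as commercial.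

**Route**

Step 1
Reactants: 1 1-(2-hydroxy-4,5-dimethoxyphenyl)ethan-1-one
Product: 2 1-(2-hydroxy-4,5-dimethoxyphenyl)butane-1,3-dione
Conditions: NaH (4 equiv), EtOAc (6 equiv), THF, 0 °C → reflux, 3 h; then aq. HCl to pH 3
Reagents that add atoms: ethyl acetate, CCOC(C)=O
Why: Crossed Claisen condensation, in which the phenoxide/ketone-enolate dianion of 1 is C-acetylated by ethyl acetate and deprotonation of the resulting β-diketone pulls the equilibrium to product; no stereocentre is formed.

Step 2
Reactants: 2 1-(2-hydroxy-4,5-dimethoxyphenyl)butane-1,3-dione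
Product: 3 6,7-dimethoxy-2-methyl-4H-chromen-4-one
Conditions: conc. H2SO4 (cat.), AcOH, 100 °C, 1 h
Reagents that add atoms: none
Why: Acid-catalysed cyclodehydration (chromone synthesis from an o-hydroxyaryl β-diketone), in which the phenol adds to the distal methyl ketone and the 2-hydroxychromanone hemiketal loses water to give the γ-pyrone; no stereocentre is formed.

Step 3
Reactants: 3 6,7-dimethoxy-2-methyl-4H-chromen-4-one; 4 [3-(benzyloxy)-4-methoxyphenyl]methanol (1.2 equiv)
Product: 7 2-{2-[3-(benzyloxy)-4-methoxyphenyl]ethyl}-6,7-dimethoxy-4H-chromen-4-one, via aldehyde 5 (not isolated), via styrylchromone 6 (not isolated)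
Conditions: [Cp*IrCl2]2 (2.5 mol%), KOtBu (30 mol%), 4 Å MS, t-AmOH, 120 °C, sealed tube, Ar, 24 h
Reagents that add atoms: none
Why: Proposed new method: hydrogen-borrowing (hydrogen-autotransfer) vinylogous C-alkylation of the 2-methyl group of a chromone by a benzylic alcohol, a substrate class on which this reactivity has not been shown; the Cp*Ir(III) alkoxide of 4 undergoes β-hydride elimination to aldehyde 5 and Cp*Ir–H, the hindered alkoxide reversibly deprotonates the vinylogously acidic 2-CH3 of 3 to a dienolate that condenses with 5 (aldol/E1cB) to the (E)-styrylchromone 6, and Ir–H returns the borrowed hydrogen by 1,6-hydride delivery to the benzylic δ-carbon of the linear dienone followed by γ-protonation, which restores the pyrone and gives 7; the endocyclic C2=C3 and the C4=O are vinylogous-ester positions and far poorer hydride acceptors, and the sieves remove water so hydroxide cannot open the pyrone; the closest known reaction types are the Ir-catalysed hydrogen-borrowing C-alkylation of methyl ketones and 2-methyl azaarenes with primary alcohols and the base-mediated condensation of 2-methylchromones with aryl aldehydes; no stereocentre is formed and the E-alkene of 6 is consumed.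

Step 4
Reactants: 7 2-{2-[3-(benzyloxy)-4-methoxyphenyl]ethyl}-6,7-dimethoxy-4H-chromen-4-one
Product: 8 2-[2-(3-hydroxy-4-methoxyphenyl)ethyl]-6,7-dimethoxy-4H-chromen-4-one
Conditions: H2 (1 atm), 10% Pd/C, EtOAc–MeOH (1:1), rt, 2–4 h
Reagents that add atoms: none
Why: Catalytic hydrogenolysis of the benzyl aryl ether, which at 1 atm and room temperature leaves the chromone C2=C3 and C=O and the aryl methyl ethers untouched and also converts any carried-over 6 into the same product; no stereocentre is involved.

**Compound list**
1 | 1-(2-hydroxy-4,5-dimethoxyphenyl)ethan-1-one (2'-hydroxy-4',5'-dimethoxyacetophenone) | CC(=O)c1cc(OC)c(OC)cc1O | starting material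
2 | 1-(2-hydroxy-4,5-dimethoxyphenyl)butane-1,3-dione | CC(=O)CC(=O)c1cc(OC)c(OC)cc1O | intermediate
3 | 6,7-dimethoxy-2-methyl-4H-chromen-4-one | Cc1cc(=O)c2cc(OC)c(OC)cc2o1 | intermediate
4 | [3-(benzyloxy)-4-methoxyphenyl]methanol | COc1ccc(CO)cc1OCc1ccccc1 | starting material
5 | 3-(benzyloxy)-4-methoxybenzaldehyde | COc1ccc(C=O)cc1OCc1ccccc1 | intermediate
6 | (E)-2-{2-[3-(benzyloxy)-4-methoxyphenyl]ethenyl}-6,7-dimethoxy-4H-chromen-4-one | COc1ccc(/C=C/c2cc(=O)c3cc(OC)c(OC)cc3o2)cc1OCc1ccccc1 | intermediate
7 | 2-{2-[3-(benzyloxy)-4-methoxyphenyl]ethyl}-6,7-dimethoxy-4H-chromen-4-one | COc1ccc(CCc2cc(=O)c3cc(OC)c(OC)cc3o2)cc1OCc1ccccc1 | intermediate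
8 | 2-[2-(3-hydroxy-4-methoxyphenyl)ethyl]-6,7-dimethoxy-4H-chromen-4-one (achiral) | COc1ccc(CCc2cc(=O)c3cc(OC)c(OC)cc3o2)cc1O | target

**Step count and risk**
Total step count: 4. Longest linear sequence: 4 steps (1 → 2 → 3 → 7 → 8); 4 is a purchased coupling partner that enters at step 3.

The three steps most likely to fail:

Step 3 (the proposed new step). The risks are slow dienolate formation with only catalytic base, hydroxide opening of the pyrone, and loss of H2 that leaves 6 unreduced (a 6/7 mixture can still be taken into step 4). The fallback uses known chemistry, sets out from 3 and comes back to the route at 8. Compound 3 is condensed with purchased 3-(benzyloxy)-4-methoxybenzaldehyde (the same compound as 5) using NaOEt in EtOH at rt to 60 °C, and the (E)-styrylchromone 6 is isolated by filtration. Hydrogenation of 6 with H2 (1 atm) and 10% Pd/C in EtOAc–MeOH then saturates the exocyclic alkene and cleaves the benzyl ether in the same flask, giving 8 directly. This fallback makes no compound outside the compound list: none F0.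

Step 1. The risks are self-condensation of ethyl acetate and incomplete C-acylation of the electron-rich, deactivated dianion. The fallback is a Baker–Venkataraman sequence that sets out from 1 and comes back at 2. Compound 1 is O-acetylated with Ac2O, pyridine and cat. DMAP to 2-acetyl-4,5-dimethoxyphenyl acetate F1. Treatment of this ester with KOtBu in THF at 0 °C → rt, followed by an AcOH quench, gives 2 by intramolecular O→C acyl transfer.

Step 4. The risks are over-reduction of the chromone C2=C3 or C4=O on prolonged exposure, or a stalled hydrogenolysis because of iridium traces. The fallback changes the protecting-group strategy to an acid-labile one, sets out from 3 and comes back at 8; it would be used only once step 3 has been established. Commercial isovanillin (3-hydroxy-4-methoxybenzaldehyde) is protected with MOMCl and iPr2NEt in CH2Cl2 to 4-methoxy-3-(methoxymethoxy)benzaldehyde F2, which is reduced with NaBH4 in MeOH to [4-methoxy-3-(methoxymethoxy)phenyl]methanol F3. This alcohol is coupled with 3 under the step 3 conditions, passing in the flask through the aldehyde again and through (E)-6,7-dimethoxy-2-{2-[4-methoxy-3-(methoxymethoxy)phenyl]ethenyl}-4H-chromen-4-one F4, to give 6,7-dimethoxy-2-{2-[4-methoxy-3-(methoxymethoxy)phenyl]ethyl}-4H-chromen-4-one F5. The MOM acetal is then removed with HCl in MeOH at 40 °C to give 8 without any hydrogenation.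

**Further compounds**
F0 | step 3 | none | none
F1 | step 1 | 2-acetyl-4,5-dimethoxyphenyl acetate | CC(=O)Oc1cc(OC)c(OC)cc1C(C)=O
F2 | step 4 | 4-methoxy-3-(methoxymethoxy)benzaldehyde | COCOc1cc(C=O)ccc1OC
F3 | step 4 | [4-methoxy-3-(methoxymethoxy)phenyl]methanol | COCOc1cc(CO)ccc1OC
F4 | step 4 | (E)-6,7-dimethoxy-2-{2-[4-methoxy-3-(methoxymethoxy)phenyl]ethenyl}-4H-chromen-4-one | COCOc1cc(/C=C/c2cc(=O)c3cc(OC)c(OC)cc3o2)ccc1OC
F5 | step 4 | 6,7-dimethoxy-2-{2-[4-methoxy-3-(methoxymethoxy)phenyl]ethyl}-4H-chromen-4-one | COCOc1cc(CCc2cc(=O)c3cc(OC)c(OC)cc3o2)ccc1OC
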